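**Retrosynthetic overview**

- The route rests on C2 of the dihydrobenzofuran ring (O1–C2–C3–C3a–C7a). C2 carries O1 and is benzylic to the catechol ring, para to one of its oxygens, so it can be raised from a CH2 group to a quinone-methide-type cation and captured by the C7a phenol.
- Disconnections, latest first: the C4 side-chain alkene (Horner–Wadsworth–Emmons with a danshensu phosphonoacetate); O1–C2 (DDQ oxidative cycloetherification of an enantiopure 2,3-diarylpropanoate); the C3–H bond (asymmetric hydrogenation of an (E)-2,3-diarylacrylic acid); the C3–aryl bond (Negishi coupling of the ring-A arylzinc with a (Z)-α-bromocinnamate).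
- Ring order: the three benzene rings are bought; the dihydrofuran ring is the only ring made (step 10), and C3 relays its configuration to C2 there.
- Every phenol, C7–O included, and the danshensu acid travel as benzyl ethers/ester, so that one benzyl-selective BCl3 step at the end leaves the C3 methyl ester and the alkene alone.

Key step: step 10

Remark: danshensu is taken as the free (R)-acid. The hand of the hydrogenation ligand that delivers the (R)-acid 11 is to be fixed on the first run, both antipodes being available.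

**Route**

Step 1
Reactants: 1 4-(benzyloxy)-3-hydroxybenzaldehyde
Product: 2 4-(benzyloxy)-2-bromo-3-hydroxybenzaldehyde
Conditions: Br2, NaOAc, Fe powder (cat.), AcOH, rt
Reagents that add atoms: bromine, BrBr
Why: Electrophilic aromatic bromination directed ortho by the free 3-OH; the position between OH and CHO is the one taken in the isovanillin series under these buffered conditions.

Step 2
Reactants: 2 4-(benzyloxy)-2-bromo-3-hydroxybenzaldehyde
Product: 3 6-(benzyloxy)-2-bromo-3-(1,3-dioxolan-2-yl)phenol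
Conditions: ethylene glycol, TsOH·H2O (cat.), PhMe, reflux, Dean–Stark
Reagents that add atoms: ethylene glycol, OCCO
Why: Acid-catalysed acetalisation driven by azeotropic water removal masks the aldehyde against the organolithium of step 5.

Step 3
Reactants: 3 6-(benzyloxy)-2-bromo-3-(1,3-dioxolan-2-yl)phenol
Product: 4 2-[4-(benzyloxy)-2-bromo-3-(methoxymethoxy)phenyl]-1,3-dioxolane
Conditions: MOMCl, iPr2NEt, CH2Cl2, 0 °C to rt
Reagents that add atoms: chloromethyl methyl ether, COCCl
Why: O-Alkylation of the phenol (MOM ether formation) under basic conditions that the dioxolane tolerates; MOM and dioxolane can later be removed together by acid without touching benzyl ethers.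

Step 4
Reactants: 5 3,4-bis(benzyloxy)benzaldehyde
Product: 6 methyl (Z)-3-[3,4-bis(benzyloxy)phenyl]-2-bromoprop-2-enoate
Conditions: Ph3P=CHCO2Me, NBS, CH2Cl2, −20 °C; then 5, K2CO3, rt
Reagents that add atoms: methyl (triphenylphosphoranylidene)acetate, COC(=O)C=P(c1ccccc1)(c1ccccc1)c1ccccc1; N-bromosuccinimide, O=C1CCC(=O)N1Br
Why: Wittig olefination with the α-bromo stabilised ylide generated in the flask by NBS bromination; a stabilised ylide is expected to place the ester trans to the aryl group, which is the (Z)-α-bromoacrylate.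

Step 5
Reactants: 4 2-[4-(benzyloxy)-2-bromo-3-(methoxymethoxy)phenyl]-1,3-dioxolane; 6 methyl (Z)-3-[3,4-bis(benzyloxy)phenyl]-2-bromoprop-2-enoate
Product: 9 methyl (E)-2-[3-(benzyloxy)-6-(1,3-dioxolan-2-yl)-2-(methoxymethoxy)phenyl]-3-[3,4-bis(benzyloxy)phenyl]prop-2-enoate, via aryllithium 7 (not isolated), via arylzinc chloride 8 (not isolated)
Conditions: n-BuLi, THF, −78 °C; ZnCl2, −78 °C to rt; then 6, Pd2(dba)3 (cat.), SPhos (cat.), THF, 50 °C
Reagents that add atoms: none
Why: Bromine–lithium exchange, transmetalation to zinc and Negishi cross-coupling with retention of alkene geometry, so the new aryl group ends cis to the β-aryl group ((E)-acrylate); SPhos is a ligand suited to di-ortho-substituted arylzinc reagents.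

Step 6
Reactants: 9 methyl (E)-2-[3-(benzyloxy)-6-(1,3-dioxolan-2-yl)-2-(methoxymethoxy)phenyl]-3-[3,4-bis(benzyloxy)phenyl]prop-2-enoate
Product: 10 (E)-2-[3-(benzyloxy)-6-(1,3-dioxolan-2-yl)-2-(methoxymethoxy)phenyl]-3-[3,4-bis(benzyloxy)phenyl]prop-2-enoic acid
Conditions: LiOH·H2O, THF/MeOH/H2O, 50 °C; then cold 1 M HCl to pH 4–5
Reagents that add atoms: lithium hydroxide, [Li+].[OH-]
Why: Ester saponification; acetal, MOM and benzyl ethers are base-stable, the brief mildly acidic work-up should spare the dioxolane, and the acid can be crystallised to geometric purity.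

Step 7
Reactants: 10 (E)-2-[3-(benzyloxy)-6-(1,3-dioxolan-2-yl)-2-(methoxymethoxy)phenyl]-3-[3,4-bis(benzyloxy)phenyl]prop-2-enoic acid
Product: 11 (R)-2-[3-(benzyloxy)-6-(1,3-dioxolan-2-yl)-2-(methoxymethoxy)phenyl]-3-[3,4-bis(benzyloxy)phenyl]propanoic acid
Conditions: [Ir(cod)(spiro-P,N ligand)]BArF (SpinPHOX or SIPHOX type, cat.), H2 (30 atm), Et3N, MeOH/THF, rt
Reagents that add atoms: none
Why: Carboxylate-directed iridium-catalysed asymmetric hydrogenation of an α-aryl-β-aryl acrylic acid; the chiral P,N ligand selects the enantioface and so sets the future C3, while benzyl ethers are inert to this homogeneous catalyst.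

Step 8
Reactants: 11 (R)-2-[3-(benzyloxy)-6-(1,3-dioxolan-2-yl)-2-(methoxymethoxy)phenyl]-3-[3,4-bis(benzyloxy)phenyl]propanoic acid
Product: 12 methyl (R)-2-[3-(benzyloxy)-6-(1,3-dioxolan-2-yl)-2-(methoxymethoxy)phenyl]-3-[3,4-bis(benzyloxy)phenyl]propanoate
Conditions: TMSCHN2, PhMe/MeOH, 0 °C to rt
Reagents that add atoms: (trimethylsilyl)diazomethane, C[Si](C)(C)C=[N+]=[N-]
Why: Methyl esterification of the carboxylic acid with TMS-diazomethane under neutral conditions, so the α-aryl stereocentre is not exposed to base.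

Step 9
Reactants: 12 methyl (R)-2-[3-(benzyloxy)-6-(1,3-dioxolan-2-yl)-2-(methoxymethoxy)phenyl]-3-[3,4-bis(benzyloxy)phenyl]propanoate
Product: 13 methyl (R)-2-[3-(benzyloxy)-6-formyl-2-hydroxyphenyl]-3-[3,4-bis(benzyloxy)phenyl]propanoate
Conditions: 2 M aq. HCl, THF/MeOH, rt
Reagents that add atoms: water, O
Why: Acid hydrolysis of both acetal-type groups (MOM ether and dioxolane) in one operation; benzyl ethers are inert and the methanol co-solvent should keep the ester–phenol pair from lactonising to a benzofuranone.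

Step 10
Reactants: 13 methyl (R)-2-[3-(benzyloxy)-6-formyl-2-hydroxyphenyl]-3-[3,4-bis(benzyloxy)phenyl]propanoate
Product: 14 methyl (2S,3S)-7-(benzyloxy)-2-[3,4-bis(benzyloxy)phenyl]-4-formyl-2,3-dihydro-1-benzofuran-3-carboxylate (trans)
Conditions: DDQ (1.1 equiv), 4 Å MS, CH2Cl2, 0 °C to rt
Reagents that add atoms: none
Why: DDQ forms a charge-transfer complex with the dibenzyloxyphenyl ring and removes hydride from the CH2 para to the 4-benzyloxy oxygen, giving a para-quinone-methide-type benzylic cation that the neighbouring phenol captures (oxidative cycloetherification, the reaction type that turns 2-hydroxy-1,3-diarylpropanes into flavans). The O1–C2 bond closes the dihydrofuran ring in a 5-exo-trig mode, the cationic carbon lying in the new ring and its quinone-methide double bond outside it. C2 is controlled by the C3 stereocentre: the aryl group should take the face anti to the C3 ester, and any cis isomer can drain to trans by reversible C2–O1 ionisation under the acidic DDQH2, a path that does not touch C3. The step needs site selectivity among this CH2, the C3–H and the three OCH2Ph groups: the para oxygen activates only the CH2, the ester destabilises a cation at C3, the formyl group makes the phenol ring the poorer donor, and unactivated benzyl aryl ethers are inert to DDQ at this temperature. Further dehydrogenation of the product to the benzofuran is held back by using close to one equivalent of oxidant at low temperature.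

Step 11
Reactants: 15 (R)-3-(3,4-dihydroxyphenyl)-2-hydroxypropanoic acid (danshensu)
Product: 16 benzyl (R)-3-[3,4-bis(benzyloxy)phenyl]-2-hydroxypropanoate
Conditions: BnBr (3.3 equiv), K2CO3, DMF, rt, under Ar
Reagents that add atoms: benzyl bromide, BrCc1ccccc1
Why: Williamson O-benzylation of the two phenoxides and the carboxylate; the secondary alcohol is not deprotonated by carbonate and the stereocentre is not involved.

Step 12
Reactants: 16 benzyl (R)-3-[3,4-bis(benzyloxy)phenyl]-2-hydroxypropanoate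
Product: 17 benzyl (R)-3-[3,4-bis(benzyloxy)phenyl]-2-{[2-(diethoxyphosphoryl)acetyl]oxy}propanoate
Conditions: (EtO)2P(O)CH2CO2H, DCC, DMAP (cat.), CH2Cl2, 0 °C to rt
Reagents that add atoms: diethylphosphonoacetic acid, CCOP(=O)(OCC)CC(=O)O
Why: Steglich esterification of the secondary alcohol; acylation at oxygen leaves the configuration of the carbinol carbon unchanged.

Step 13
Reactants: 14 methyl (2S,3S)-7-(benzyloxy)-2-[3,4-bis(benzyloxy)phenyl]-4-formyl-2,3-dihydro-1-benzofuran-3-carboxylate; 17 benzyl (R)-3-[3,4-bis(benzyloxy)phenyl]-2-{[2-(diethoxyphosphoryl)acetyl]oxy}propanoate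
Product: 18 methyl (2S,3S)-7-(benzyloxy)-4-[(E)-3-({(R)-1-(benzyloxy)-3-[3,4-bis(benzyloxy)phenyl]-1-oxopropan-2-yl}oxy)-3-oxoprop-1-en-1-yl]-2-[3,4-bis(benzyloxy)phenyl]-2,3-dihydro-1-benzofuran-3-carboxylate
Conditions: LiCl, iPr2NEt, MeCN, 0 °C to rt
Reagents that add atoms: none
Why: Horner–Wadsworth–Emmons olefination under Masamune–Roush conditions, which should give the (E)-enoate; the LiCl/amine base is too weak to deprotonate C3, to open the ring by E1cB or to epimerise the danshensu centre.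

Step 14
Reactants: 18 methyl (2S,3S)-7-(benzyloxy)-4-[(E)-3-({(R)-1-(benzyloxy)-3-[3,4-bis(benzyloxy)phenyl]-1-oxopropan-2-yl}oxy)-3-oxoprop-1-en-1-yl]-2-[3,4-bis(benzyloxy)phenyl]-2,3-dihydro-1-benzofuran-3-carboxylate
Product: 19 monomethyl lithospermate
Conditions: BCl3 (excess), C6HMe5, CH2Cl2, −78 to −20 °C; then aq. work-up
Reagents that add atoms: none
Why: Lewis-acid debenzylation with pentamethylbenzene as non-basic cation scavenger cleaves the five aryl benzyl ethers and the benzyl ester at a temperature where the methyl ester, the enoate ester and the alkene should be untouched; ionisation of C2–O1 is disfavoured by the adjacent ester and the low temperature.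

**Compound list**

1 | 4-(benzyloxy)-3-hydroxybenzaldehyde | O=Cc1ccc(OCc2ccccc2)c(O)c1 | starting material
2 | 4-(benzyloxy)-2-bromo-3-hydroxybenzaldehyde | O=Cc1ccc(OCc2ccccc2)c(O)c1Br | intermediate
3 | 6-(benzyloxy)-2-bromo-3-(1,3-dioxolan-2-yl)phenol | Oc1c(Br)c(C2OCCO2)ccc1OCc1ccccc1 | intermediate
4 | 2-[4-(benzyloxy)-2-bromo-3-(methoxymethoxy)phenyl]-1,3-dioxolane | COCOc1c(Br)c(C2OCCO2)ccc1OCc1ccccc1 | intermediate
5 | 3,4-bis(benzyloxy)benzaldehyde | O=Cc1ccc(OCc2ccccc2)c(OCc2ccccc2)c1 | starting material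
6 | methyl (Z)-3-[3,4-bis(benzyloxy)phenyl]-2-bromoprop-2-enoate | COC(=O)/C(Br)=C/c1ccc(OCc2ccccc2)c(OCc2ccccc2)c1 | intermediate
7 | [3-(benzyloxy)-6-(1,3-dioxolan-2-yl)-2-(methoxymethoxy)phenyl]lithium | [Li]c1c(OCOC)c(OCc2ccccc2)ccc1C1OCCO1 | intermediate (not isolated)
8 | [3-(benzyloxy)-6-(1,3-dioxolan-2-yl)-2-(methoxymethoxy)phenyl]zinc chloride | Cl[Zn]c1c(OCOC)c(OCc2ccccc2)ccc1C1OCCO1 | intermediate (not isolated)
9 | methyl (E)-2-[3-(benzyloxy)-6-(1,3-dioxolan-2-yl)-2-(methoxymethoxy)phenyl]-3-[3,4-bis(benzyloxy)phenyl]prop-2-enoate | COC(=O)/C(=C/c1ccc(OCc2ccccc2)c(OCc2ccccc2)c1)c1c(OCOC)c(OCc2ccccc2)ccc1C1OCCO1 | intermediate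
10 | (E)-2-[3-(benzyloxy)-6-(1,3-dioxolan-2-yl)-2-(methoxymethoxy)phenyl]-3-[3,4-bis(benzyloxy)phenyl]prop-2-enoic acid | OC(=O)/C(=C/c1ccc(OCc2ccccc2)c(OCc2ccccc2)c1)c1c(OCOC)c(OCc2ccccc2)ccc1C1OCCO1 | intermediate
11 | (R)-2-[3-(benzyloxy)-6-(1,3-dioxolan-2-yl)-2-(methoxymethoxy)phenyl]-3-[3,4-bis(benzyloxy)phenyl]propanoic acid | OC(=O)[C@H](Cc1ccc(OCc2ccccc2)c(OCc2ccccc2)c1)c1c(OCOC)c(OCc2ccccc2)ccc1C1OCCO1 | intermediate
12 | methyl (R)-2-[3-(benzyloxy)-6-(1,3-dioxolan-2-yl)-2-(methoxymethoxy)phenyl]-3-[3,4-bis(benzyloxy)phenyl]propanoate | COC(=O)[C@H](Cc1ccc(OCc2ccccc2)c(OCc2ccccc2)c1)c1c(OCOC)c(OCc2ccccc2)ccc1C1OCCO1 | intermediate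
13 | methyl (R)-2-[3-(benzyloxy)-6-formyl-2-hydroxyphenyl]-3-[3,4-bis(benzyloxy)phenyl]propanoate | COC(=O)[C@H](Cc1ccc(OCc2ccccc2)c(OCc2ccccc2)c1)c1c(C=O)ccc(OCc2ccccc2)c1O | intermediate (key-step precursor)
14 | methyl (2S,3S)-7-(benzyloxy)-2-[3,4-bis(benzyloxy)phenyl]-4-formyl-2,3-dihydro-1-benzofuran-3-carboxylate | COC(=O)[C@H]1c2c(C=O)ccc(OCc3ccccc3)c2O[C@@H]1c1ccc(OCc2ccccc2)c(OCc2ccccc2)c1 | intermediate (key-step product)
15 | (R)-3-(3,4-dihydroxyphenyl)-2-hydroxypropanoic acid (danshensu) | O=C(O)[C@H](O)Cc1ccc(O)c(O)c1 | starting material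
16 | benzyl (R)-3-[3,4-bis(benzyloxy)phenyl]-2-hydroxypropanoate | O=C(OCc1ccccc1)[C@H](O)Cc1ccc(OCc2ccccc2)c(OCc2ccccc2)c1 | intermediate
17 | benzyl (R)-3-[3,4-bis(benzyloxy)phenyl]-2-{[2-(diethoxyphosphoryl)acetyl]oxy}propanoate | CCOP(=O)(OCC)CC(=O)O[C@H](Cc1ccc(OCc2ccccc2)c(OCc2ccccc2)c1)C(=O)OCc1ccccc1 | intermediate
18 | hexabenzyl-protected monomethyl lithospermate (name as in step 13) | COC(=O)[C@H]1c2c(/C=C/C(=O)O[C@H](Cc3ccc(OCc4ccccc4)c(OCc4ccccc4)c3)C(=O)OCc3ccccc3)ccc(OCc3ccccc3)c2O[C@@H]1c1ccc(OCc2ccccc2)c(OCc2ccccc2)c1 | intermediate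
19 | monomethyl lithospermate | COC(=O)[C@H]1c2c(/C=C/C(=O)O[C@H](Cc3ccc(O)c(O)c3)C(=O)O)ccc(O)c2O[C@@H]1c1ccc(O)c(O)c1 | target

**Step count**

Total: 14 steps. Longest linear sequence: 11 steps (1, 2, 3, 5, 6, 7, 8, 9, 10, 13, 14). Step 4 and steps 11–12 are side branches.

**Steps most likely to fail**

1. Step 10 (oxidative cycloetherification). Oxidation of the free phenol ring, or further dehydrogenation of the closed product to the benzofuran, may compete with cation capture; hydride abstraction may also be slowed by the neighbouring ester.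
Fallback: separate the C–H oxidation from the ring closure, with the phenol masked during oxidation. It sets out from 12. Selective hydrolysis of the dioxolane (PPTS, wet acetone, 40 °C) with the aryl MOM ether kept should give methyl (R)-2-[3-(benzyloxy)-6-formyl-2-(methoxymethoxy)phenyl]-3-[3,4-bis(benzyloxy)phenyl]propanoate F1. DDQ in AcOH/CH2Cl2 should then trap the benzylic cation intermolecularly as methyl (2S,3RS)-3-acetoxy-2-[3-(benzyloxy)-6-formyl-2-(methoxymethoxy)phenyl]-3-[3,4-bis(benzyloxy)phenyl]propanoate F2, whose acetoxy group blocks a second oxidation. TFA in CH2Cl2 then removes the MOM group and ionises the benzylic acetate, and the freed phenol closes the ring by SN1 cycloetherification under thermodynamic (trans) control, coming back to the route at 14.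

2. Step 14 (global debenzylation). Lewis-acid ionisation of the benzylic C2–O1 ether may open the ring, with trapping of the cation by the scavenger; the benzyl ester may also cleave incompletely at a temperature the core tolerates.
Fallback: remove all benzyl groups by hydrogenolysis while no alkene is present and join the unprotected halves afterwards. It sets out from 14 and 16. Hydrogenolysis of 14 (H2, Pd/C, EtOAc, stopped once the ethers are gone so that the aryl aldehyde survives) should give methyl (2S,3S)-2-(3,4-dihydroxyphenyl)-4-formyl-7-hydroxy-2,3-dihydro-1-benzofuran-3-carboxylate F3. Alcohol 16 with Meldrum's acid (PhMe, 90 °C) should give the malonate half-ester 3-({(R)-1-(benzyloxy)-3-[3,4-bis(benzyloxy)phenyl]-1-oxopropan-2-yl}oxy)-3-oxopropanoic acid F4, and hydrogenolysis of this (H2, Pd/C) should give (R)-2-[(carboxyacetyl)oxy]-3-(3,4-dihydroxyphenyl)propanoic acid F5. Doebner–Knoevenagel condensation of F3 with F5 (pyridine, piperidine cat., 50 °C) should then form the (E)-enoate with loss of CO2 and come back to the route at 19.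

3. Step 7 (asymmetric hydrogenation). The di-ortho-substituted α-aryl group may give low conversion or poor enantioface selectivity.
Fallback: set the centre by auxiliary-controlled alkylation in place of hydrogenation. It sets out from 4. Palladium-catalysed coupling of 4 with the Reformatsky reagent BrZnCH2CO2Et (Pd(dba)2, Q-Phos, THF) should give ethyl 2-[3-(benzyloxy)-6-(1,3-dioxolan-2-yl)-2-(methoxymethoxy)phenyl]acetate F6, and saponification (LiOH) should give 2-[3-(benzyloxy)-6-(1,3-dioxolan-2-yl)-2-(methoxymethoxy)phenyl]acetic acid F7. Mixed-anhydride acylation (PivCl, Et3N) of lithiated (R)-4-benzyl-2-oxazolidinone should give (R)-4-benzyl-3-{2-[3-(benzyloxy)-6-(1,3-dioxolan-2-yl)-2-(methoxymethoxy)phenyl]acetyl}oxazolidin-2-one F8. Evans alkylation of its sodium (Z)-enolate (NaHMDS, THF, −78 °C) with commercial 3,4-bis(benzyloxy)benzyl bromide, on the face away from the auxiliary benzyl group, should give (R)-4-benzyl-3-{(R)-2-[3-(benzyloxy)-6-(1,3-dioxolan-2-yl)-2-(methoxymethoxy)phenyl]-3-[3,4-bis(benzyloxy)phenyl]propanoyl}oxazolidin-2-one F9. Cleavage with LiOH/H2O2 (THF/H2O, 0 °C) comes back to the route at 11.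

**Further compounds**

F1 | step 10 | methyl (R)-2-[3-(benzyloxy)-6-formyl-2-(methoxymethoxy)phenyl]-3-[3,4-bis(benzyloxy)phenyl]propanoate | COC(=O)[C@H](Cc1ccc(OCc2ccccc2)c(OCc2ccccc2)c1)c1c(OCOC)c(OCc2ccccc2)ccc1C=O
F2 | step 10 | methyl (2S,3RS)-3-acetoxy-2-[3-(benzyloxy)-6-formyl-2-(methoxymethoxy)phenyl]-3-[3,4-bis(benzyloxy)phenyl]propanoate | COC(=O)[C@H](C(OC(C)=O)c1ccc(OCc2ccccc2)c(OCc2ccccc2)c1)c1c(OCOC)c(OCc2ccccc2)ccc1C=O
F3 | step 14 | methyl (2S,3S)-2-(3,4-dihydroxyphenyl)-4-formyl-7-hydroxy-2,3-dihydro-1-benzofuran-3-carboxylate | COC(=O)[C@H]1c2c(C=O)ccc(O)c2O[C@@H]1c1ccc(O)c(O)c1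
F4 | step 14 | 3-({(R)-1-(benzyloxy)-3-[3,4-bis(benzyloxy)phenyl]-1-oxopropan-2-yl}oxy)-3-oxopropanoic acid | OC(=O)CC(=O)O[C@H](Cc1ccc(OCc2ccccc2)c(OCc2ccccc2)c1)C(=O)OCc1ccccc1
F5 | step 14 | (R)-2-[(carboxyacetyl)oxy]-3-(3,4-dihydroxyphenyl)propanoic acid | OC(=O)CC(=O)O[C@H](Cc1ccc(O)c(O)c1)C(=O)O
F6 | step 7 | ethyl 2-[3-(benzyloxy)-6-(1,3-dioxolan-2-yl)-2-(methoxymethoxy)phenyl]acetate | CCOC(=O)Cc1c(OCOC)c(OCc2ccccc2)ccc1C1OCCO1
F7 | step 7 | 2-[3-(benzyloxy)-6-(1,3-dioxolan-2-yl)-2-(methoxymethoxy)phenyl]acetic acid | OC(=O)Cc1c(OCOC)c(OCc2ccccc2)ccc1C1OCCO1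
F8 | step 7 | (R)-4-benzyl-3-{2-[3-(benzyloxy)-6-(1,3-dioxolan-2-yl)-2-(methoxymethoxy)phenyl]acetyl}oxazolidin-2-one | O=C(Cc1c(OCOC)c(OCc2ccccc2)ccc1C1OCCO1)N1[C@H](Cc2ccccc2)COC1=O
F9 | step 7 | (R)-4-benzyl-3-{(R)-2-[3-(benzyloxy)-6-(1,3-dioxolan-2-yl)-2-(methoxymethoxy)phenyl]-3-[3,4-bis(benzyloxy)phenyl]propanoyl}oxazolidin-2-one | O=C([C@H](Cc1ccc(OCc2ccccc2)c(OCc2ccccc2)c1)c1c(OCOC)c(OCc2ccccc2)ccc1C1OCCO1)N1[C@H](Cc2ccccc2)COC1=O
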